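If each exchange in the flask has come level with its reverse by the end, one ratio gives the shares of the complexes there.

starting complex 0.50 mM; incoming ligand 2.00 mM (fed, over 2.5 s); time 20 min

    starting complex + incoming ligand ⇌ leaving ligand + complex with one exchanged (K1 = 20, k1 = 36 L mol⁻¹ s⁻¹)
    complex with one exchanged + incoming ligand ⇌ leaving ligand + complex with two exchanged (K2 = 0.42, k2 = 58 L mol⁻¹ s⁻¹)
    complex with two exchanged + incoming ligand ⇌ leaving ligand + complex with three exchanged (K3 = 4.7, k3 = 13 L mol⁻¹ s⁻¹)

- the reaction counts as stopped when no species that holds the starting complex changes by six tenths of a point or more over the second half of the time
- run time (flask): 20 min

- why nothing more happens at 20 min, or that something still does (forward and back rates have come level / it is still moving / the incoming ligand has run out first)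
- conversion of starting complex at 20 min
- amount of complex with three exchanged at 20 min, in percent of the starting complex charged
- amount of complex with one exchanged at 20 min, in percent of the starting complex charged

We expect this thermodynamic control in the flask. The forward half-lives of the starting complex, the complex with one exchanged and the complex with two exchanged are 0.16 min, 0.10 min and 0.44 min, with the other charges counted whole and the way back not counted. Each is short against 20 min.

At balance, each complex's share equals the share of the one before it, times that step's equilibrium constant, times the ratio of free incoming to free leaving ligand. That ratio depends in turn on the shares. Per complex charged, the flask holds 4.00 incoming ligands. A mean number of exchanges per complex therefore frees that number of leaving ligands and removes as many incoming ones.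

So we set up a small table. Each row is a trial mean number. One column holds the ratio that the trial leaves, and the other holds the mean number which that ratio gives back.

The first row tries 2. It leaves a ratio of 1.00 and gives back 2.25, more than the trial. The second row tries 3. It leaves 0.333 and gives back 1.28, less than the trial.

Reading the columns against each other, the consistent number lies between the rows. A straight line puts it at 2.13. This gives the free-ligand ratio, 0.879, free incoming ligand over free leaving ligand at balance.

The relative shares then sum to 51.9, with the starting complex counted as one. We reckon a conversion of 98.1%, 51.7% of the complex with three exchanged and 33.9% of the complex with one exchanged. We reckon incoming ligand left at 46.8% of its charge, so it has not run out, and with the forward half-lives short against 20 min we expect forward and back rates to have come level.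

The forecast also says forward and back rates have come level, on the ground that “the flask sits at equilibrium”. It gives a conversion of 98%, 51.4% of the complex with three exchanged, below our value, and 34.2% of the complex with one exchanged, above our value.

In the simulation of the flask forward and back rates have come level, with a conversion of 98.0%, 51.4% of the complex with three exchanged and 34.1% of the complex with one exchanged. In the neighbouring flask with 5.0 mM of incoming ligand, the same two rows leave ratios of 4.00 and 2.33. These give back 2.89 and 2.76, and the line crosses at 2.79. The ratio there rises from 0.879 to 2.59. We reckon 86.2% of the complex with three exchanged and 6.53% of the complex with one exchanged. That neighbouring flask gives 86.2% and 6.56%.

Its constants are made up; what happens was integrated by code.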